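**Retrosynthetic overview**
1. Target ⇐ desilylation ⇐ SN1′ hydration of primary allylic bromide 16, which re-creates the C1 carbinol under control of the ring halogens ⇐ ketone 7 + alkenyllithium from 13.
2. Ketone 7 ⇐ bromochlorohydrin 6 ⇐ hydroxyl-relayed chloroetherification and C–O→C–Br exchange on (1S)-4-methylcyclohex-3-en-1-ol 3.
3. Alcohol 3 ⇐ key ring expansion (cationic cyclopropylcarbinyl→homoallyl opening) of the methyl carbinol from bicyclo[3.1.0]hexan-2-one 1.
4. Side chain 13 ⇐ CBS reduction ⇐ dienolate allylation of 3-methylbut-3-en-2-one with 2,3-dibromopropene.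
5. Ring order: bought bicyclo[3.1.0]hexane → cyclohexene (ring expansion, the only carbocycle-forming event) → transient 7-oxabicyclo[2.2.1]heptane relay → cyclohexane.

Assumption: (1S,5R)-bicyclo[3.1.0]hexan-2-one is bought as the single enantiomer (otherwise two known steps from commercial enantiopure 1,2-epoxyhex-5-ene: intramolecular carbenoid cyclopropanation, then alcohol oxidation).

**Route**

Step 1
Reactants: 1 (1S,5R)-bicyclo[3.1.0]hexan-2-one
Product: 3 (1S)-4-methylcyclohex-3-en-1-ol, via tertiary carbinol 2 (not isolated)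
Conditions: MeMgBr, Et2O, −78 → 0 °C; then 1 M H2SO4, THF, 23 °C
Reagents that add atoms: methylmagnesium bromide C[Mg]Br; water O
Why: Grignard addition then acid-triggered cyclopropylcarbinyl-to-homoallyl ring expansion (the i-steroid / sabinene hydrate → terpinen-4-ol rearrangement, a stepwise cationic skeletal change): water opens the tertiary cation at C5 with inversion, turning the five-membered ring into the cyclohexene and transcribing the bridgehead configuration of 1 into the (1S)-carbinol, which reduction of the pseudo-symmetric ketone cannot deliver.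

Step 2
Reactants: 3 (1S)-4-methylcyclohex-3-en-1-ol
Product: 6 (1S,3R,4R)-4-bromo-3-chloro-4-methylcyclohexan-1-ol, via chloro ether 4 (not isolated), via silyl ether 5 (not isolated)
Conditions: N-chlorosuccinimide, Ph3P=S (5 mol %), CH2Cl2, 0 °C; then Me3SiBr (2.5 equiv), ZnBr2 (10 mol %), −40 → 0 °C; then MeOH, K2CO3
Reagents that add atoms: N-chlorosuccinimide O=C1CCC(=O)N1Cl; bromotrimethylsilane C[Si](C)(C)Br
Why: Chloroetherification then Lewis-acid ether cleavage: Cl+ adds anti to the hydroxyl, which closes on the tertiary alkene carbon (sets 3R and the C4–O bond), and Me3SiBr/ZnBr2 ionises the tertiary bridgehead C–O with anti β-chlorine participation so bromide returns with retention (4R, Br trans to Cl, cis to OH).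

Step 3
Reactants: 6 (1S,3R,4R)-4-bromo-3-chloro-4-methylcyclohexan-1-ol
Product: 7 (3R,4R)-4-bromo-3-chloro-4-methylcyclohexan-1-one
Conditions: Dess–Martin periodinane, NaHCO3, CH2Cl2, 0 → 23 °C
Reagents that add atoms: none
Why: Dess–Martin oxidation under buffered neutral conditions gives the β-chloro ketone without E1cB loss of HCl; C1 is given up deliberately because step 9 re-sets it from C3/C4.

Step 4
Reactants: 8 3-methylbut-3-en-2-one, 9 2,3-dibromoprop-1-ene
Product: 11 6-bromo-2-methylhepta-1,6-dien-3-one, via lithium dienolate 10 (not isolated)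
Conditions: i-Pr2NLi (LDA), THF, −78 °C; DMPU; then 9, −78 → −40 °C
Reagents that add atoms: none
Why: Kinetic α′-deprotonation and SN2 allylation of the cross-conjugated lithium dienolate by the allylic bromide of 9 (the vinylic bromide is inert) builds the whole C8–C13 chain in one enolate alkylation.

Step 5
Reactants: 11 6-bromo-2-methylhepta-1,6-dien-3-one
Product: 12 (3R)-6-bromo-2-methylhepta-1,6-dien-3-ol
Conditions: (S)-1-methyl-3,3-diphenyltetrahydro-1H,3H-pyrrolo[1,2-c][1,3,2]oxazaborole [(S)-Me-CBS, 10 mol %], BH3·SMe2, THF, −30 °C; MeOH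
Reagents that add atoms: none
Why: Corey–Bakshi–Shibata reduction: the isopropenyl group acts as the large substituent, so the (S)-catalyst delivers hydride to give the (3R)-allylic alcohol by 1,2-reduction.

Step 6
Reactants: 12 (3R)-6-bromo-2-methylhepta-1,6-dien-3-ol
Product: 13 {[(3R)-6-bromo-2-methylhepta-1,6-dien-3-yl]oxy}(tert-butyl)dimethylsilane
Conditions: t-BuMe2SiCl, imidazole, DMF, 23 °C
Reagents that add atoms: tert-butyldimethylsilyl chloride CC(C)(C)[Si](C)(C)Cl
Why: Silyl ether formation protects the allylic alcohol through the organolithium and bromination steps, and its bulk disfavours oxygen participation in step 9.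

Step 7
Reactants: 13 {[(3R)-6-bromo-2-methylhepta-1,6-dien-3-yl]oxy}(tert-butyl)dimethylsilane, 7 (3R,4R)-4-bromo-3-chloro-4-methylcyclohexan-1-one
Product: 15 C1-epimer mixture of (3R,4R)-4-bromo-1-[(5R)-5-{[tert-butyl(dimethyl)silyl]oxy}-6-methylhepta-1,6-dien-2-yl]-3-chloro-4-methylcyclohexan-1-ol, via alkenyllithium 14 (not isolated)
Conditions: t-BuLi (2.0 equiv), Et2O, −78 °C; transfer into 7 + anhydrous CeCl3, THF, −78 °C; sat. aq. NH4Cl
Reagents that add atoms: none
Why: Bromine–lithium exchange then CeCl3-mediated 1,2-addition to the enolisable β-chloro ketone forms the C1–C8 bond; attack anti to the axial C3–Cl should favour the unwanted C1 epimer, which is immaterial because steps 8 and 9 erase and re-set C1.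

Step 8
Reactants: 15 C1-epimer mixture of the tertiary allylic alcohol
Product: 16 {[(3R)-7-bromo-6-[(3R,4R)-4-bromo-3-chloro-4-methylcyclohexylidene]-2-methylhept-1-en-3-yl]oxy}(tert-butyl)dimethylsilane (E/Z mixture)
Conditions: PBr3 (0.4 equiv), pyridine (0.2 equiv), Et2O, −30 → 0 °C
Reagents that add atoms: phosphorus tribromide BrP(Br)Br
Why: SN2′/SNi′ bromination of a tertiary allylic alcohol (linalool → geranyl bromide type) funnels both C1 epimers into one constitution, the primary allylic bromide with an exocyclic tetrasubstituted alkene.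

Step 9
Reactants: 16 primary allylic bromide (E/Z mixture)
Product: 17 (1S,3R,4R)-4-bromo-1-[(5R)-5-{[tert-butyl(dimethyl)silyl]oxy}-6-methylhepta-1,6-dien-2-yl]-3-chloro-4-methylcyclohexan-1-ol
Conditions: acetone–H2O (4:1), 2,6-lutidine (1.5 equiv), 0 → 23 °C
Reagents that add atoms: water O
Why: Proposed new method: a stereoconvergent SN1′ hydration that re-sets the carbinol – both alkene isomers ionise to one exocyclic allyl cation, water attacks the ring terminus (larger positive charge) from the equatorial face anti to the axial C3–Cl of the trans-diaxial bromochloride chair so OH ends cis to Br (1S), and the buffer prevents re-ionisation while the β-chloro-deactivated tertiary bromide stays intact; the closest known reaction type is the SN1′ solvolysis of prenyl or geranyl halides to tertiary linalool-type alcohols, not yet shown with a vicinal dihalide as the only facial control element.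

Step 10
Reactants: 17 silyl-protected target
Product: 18 (1S,3R,4R)-4-bromo-3-chloro-1-[(5R)-5-hydroxy-6-methylhepta-1,6-dien-2-yl]-4-methylcyclohexan-1-ol
Conditions: Bu4NF–AcOH (1:1), THF, 0 → 23 °C
Reagents that add atoms: none
Why: Fluoride desilylation buffered with acetic acid frees the secondary allylic alcohol without E2 of the tertiary bromide or ionisation of the tertiary allylic alcohol.

**Compound list**
1 | (1S,5R)-bicyclo[3.1.0]hexan-2-one | O=C1CC[C@@H]2C[C@H]12 | starting material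
2 | (1S,2R,5R)-2-methylbicyclo[3.1.0]hexan-2-ol (major adduct; C2 is erased on ionisation) | C[C@@]1(O)CC[C@@H]2C[C@H]12 | intermediate
3 | (1S)-4-methylcyclohex-3-en-1-ol | CC1=CC[C@@H](O)CC1 | intermediate
4 | (1R,2R,4S)-2-chloro-1-methyl-7-oxabicyclo[2.2.1]heptane (chlorine anti to the oxygen bridge) | C[C@@]12CC[C@@H](C[C@H]1Cl)O2 | intermediate
5 | {[(1S,3R,4R)-4-bromo-3-chloro-4-methylcyclohexyl]oxy}trimethylsilane | C[Si](C)(C)O[C@H]1CC[C@@](C)(Br)[C@H](Cl)C1 | intermediate
6 | (1S,3R,4R)-4-bromo-3-chloro-4-methylcyclohexan-1-ol | O[C@H]1CC[C@@](C)(Br)[C@H](Cl)C1 | intermediate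
7 | (3R,4R)-4-bromo-3-chloro-4-methylcyclohexan-1-one | O=C1CC[C@@](C)(Br)[C@H](Cl)C1 | intermediate
8 | 3-methylbut-3-en-2-one | CC(=O)C(C)=C | starting material
9 | 2,3-dibromoprop-1-ene | BrCC(Br)=C | starting material
10 | lithium 3-methylbuta-1,3-dien-2-olate | [Li]OC(=C)C(C)=C | intermediate
11 | 6-bromo-2-methylhepta-1,6-dien-3-one | C=C(C)C(=O)CCC(Br)=C | intermediate
12 | (3R)-6-bromo-2-methylhepta-1,6-dien-3-ol | C=C(C)[C@H](O)CCC(Br)=C | intermediate
13 | {[(3R)-6-bromo-2-methylhepta-1,6-dien-3-yl]oxy}(tert-butyl)dimethylsilane | C=C(C)[C@H](O[Si](C)(C)C(C)(C)C)CCC(Br)=C | intermediate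
14 | [(5R)-5-{[tert-butyl(dimethyl)silyl]oxy}-6-methylhepta-1,6-dien-2-yl]lithium | C=C(C)[C@H](O[Si](C)(C)C(C)(C)C)CCC([Li])=C | intermediate
15 | (3R,4R)-4-bromo-1-[(5R)-5-{[tert-butyl(dimethyl)silyl]oxy}-6-methylhepta-1,6-dien-2-yl]-3-chloro-4-methylcyclohexan-1-ol, both C1 epimers | C=C(C)[C@H](O[Si](C)(C)C(C)(C)C)CCC(=C)C1(O)CC[C@@](C)(Br)[C@H](Cl)C1 | intermediate
16 | {[(3R)-7-bromo-6-[(3R,4R)-4-bromo-3-chloro-4-methylcyclohexylidene]-2-methylhept-1-en-3-yl]oxy}(tert-butyl)dimethylsilane, E/Z mixture | C=C(C)[C@H](O[Si](C)(C)C(C)(C)C)CCC(CBr)=C1CC[C@@](C)(Br)[C@H](Cl)C1 | intermediate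
17 | (1S,3R,4R)-4-bromo-1-[(5R)-5-{[tert-butyl(dimethyl)silyl]oxy}-6-methylhepta-1,6-dien-2-yl]-3-chloro-4-methylcyclohexan-1-ol | C=C(C)[C@H](O[Si](C)(C)C(C)(C)C)CCC(=C)[C@]1(O)CC[C@@](C)(Br)[C@H](Cl)C1 | intermediate
18 | (1S,3R,4R)-4-bromo-3-chloro-1-[(5R)-5-hydroxy-6-methylhepta-1,6-dien-2-yl]-4-methylcyclohexan-1-ol | C=C(C)[C@H](O)CCC(=C)[C@]1(O)CC[C@@](C)(Br)[C@H](Cl)C1 | target

**Totals and risks**
Total steps: 10. Longest linear sequence: 7 (steps 1, 2, 3, 7, 8, 9, 10; the chain branch 4, 5, 6, 7, 8, 9, 10 is equally long).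

Three steps most likely to fail:

Step 2. The silyl bromide may open the secondary bridgehead C–O of 4 by SN2 instead of ionising the β-chloro-deactivated tertiary C–O. The fallback sets out from 3: chloro ether 4 is isolated after the same chloroetherification and cleaved by acylative ether cleavage with acetyl bromide/ZnBr2 at −40 °C. This activates the ether as an acyloxonium ion and leaves only the SN1 path at the tertiary carbon, giving (1S,3R,4R)-4-bromo-3-chloro-4-methylcyclohexyl acetate F1. Methanolysis (K2CO3, MeOH) then comes back to the route at 6.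

Step 7. The alkenyl organometallic may enolise the β-chloro ketone (E1cB loss of HCl) or attack the tertiary bromide. The fallback sets out from 3 and 13 and never lets an organometallic meet the halogens.
- 3 is esterified to (1S)-4-methylcyclohex-3-en-1-yl 2,4,6-tri(propan-2-yl)benzoate F2.
- 13 is converted (t-BuLi, then 2-isopropoxy-4,4,5,5-tetramethyl-1,3,2-dioxaborolane) into the alkenyl boronic ester tert-butyl(dimethyl){[(3R)-2-methyl-6-(4,4,5,5-tetramethyl-1,3,2-dioxaborolan-2-yl)hepta-1,6-dien-3-yl]oxy}silane F3.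
- Lithiation–borylation of F2 (s-BuLi/TMEDA, then F3) proceeds by a stereospecific 1,2-metallate shift to the tertiary boronic ester 2-[(1R)-1-[(5R)-5-{[tert-butyl(dimethyl)silyl]oxy}-6-methylhepta-1,6-dien-2-yl]-4-methylcyclohex-3-en-1-yl]-4,4,5,5-tetramethyl-1,3,2-dioxaborolane F4.
- Oxidation (NaOH/H2O2) gives (1S)-1-[(5R)-5-{[tert-butyl(dimethyl)silyl]oxy}-6-methylhepta-1,6-dien-2-yl]-4-methylcyclohex-3-en-1-ol F5.
- Chloroetherification (N-chlorosuccinimide, Ph3P=S) gives tert-butyl{[(3R)-6-[(1S,3R,4R)-3-chloro-4-methyl-7-oxabicyclo[2.2.1]heptan-1-yl]-2-methylhepta-1,6-dien-3-yl]oxy}dimethylsilane F6.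
- Excess Me3SiBr/ZnBr2 opens both C–O bonds of F6 (allylic C1–O to the primary allylic bromide, tertiary C4–O to the bromide with retention) and comes back to the route at 16.

Step 9 (the proposed new step). Water may attack the primary terminus, the wrong face, or lose out to the silyl ether oxygen. The fallback uses known chemistry and sets out from 16.
- PhSNa (THF, −20 °C) displaces the primary allylic bromide to give tert-butyl{[(3R)-6-[(3R,4R)-4-bromo-3-chloro-4-methylcyclohexylidene]-2-methyl-7-(phenylsulfanyl)hept-1-en-3-yl]oxy}dimethylsilane F7.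
- mCPBA (1 equiv, −78 °C) gives the sulfoxide tert-butyl{[(3R)-7-(benzenesulfinyl)-6-[(3R,4R)-4-bromo-3-chloro-4-methylcyclohexylidene]-2-methylhept-1-en-3-yl]oxy}dimethylsilane F8.
- Mislow–Evans [2,3] rearrangement with Et2NH in MeOH as thiophile delivers oxygen only to C1, from the same less hindered face, and comes back to the route at 17.

Further compounds
F1 | step 2 | (1S,3R,4R)-4-bromo-3-chloro-4-methylcyclohexyl acetate | CC(=O)O[C@H]1CC[C@@](C)(Br)[C@H](Cl)C1
F2 | step 7 | (1S)-4-methylcyclohex-3-en-1-yl 2,4,6-tri(propan-2-yl)benzoate | CC1=CC[C@@H](OC(=O)c2c(C(C)C)cc(C(C)C)cc2C(C)C)CC1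
F3 | step 7 | tert-butyl(dimethyl){[(3R)-2-methyl-6-(4,4,5,5-tetramethyl-1,3,2-dioxaborolan-2-yl)hepta-1,6-dien-3-yl]oxy}silane | C=C(C)[C@H](O[Si](C)(C)C(C)(C)C)CCC(=C)B1OC(C)(C)C(C)(C)O1
F4 | step 7 | 2-[(1R)-1-[(5R)-5-{[tert-butyl(dimethyl)silyl]oxy}-6-methylhepta-1,6-dien-2-yl]-4-methylcyclohex-3-en-1-yl]-4,4,5,5-tetramethyl-1,3,2-dioxaborolane | C=C(C)[C@H](O[Si](C)(C)C(C)(C)C)CCC(=C)[C@@]1(B2OC(C)(C)C(C)(C)O2)CC=C(C)CC1
F5 | step 7 | (1S)-1-[(5R)-5-{[tert-butyl(dimethyl)silyl]oxy}-6-methylhepta-1,6-dien-2-yl]-4-methylcyclohex-3-en-1-ol | C=C(C)[C@H](O[Si](C)(C)C(C)(C)C)CCC(=C)[C@@]1(O)CC=C(C)CC1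
F6 | step 7 | tert-butyl{[(3R)-6-[(1S,3R,4R)-3-chloro-4-methyl-7-oxabicyclo[2.2.1]heptan-1-yl]-2-methylhepta-1,6-dien-3-yl]oxy}dimethylsilane | C=C(C)[C@H](O[Si](C)(C)C(C)(C)C)CCC(=C)[C@@]12CC[C@@](C)(O1)[C@H](Cl)C2
F7 | step 9 | tert-butyl{[(3R)-6-[(3R,4R)-4-bromo-3-chloro-4-methylcyclohexylidene]-2-methyl-7-(phenylsulfanyl)hept-1-en-3-yl]oxy}dimethylsilane | C=C(C)[C@H](O[Si](C)(C)C(C)(C)C)CCC(CSc1ccccc1)=C1CC[C@@](C)(Br)[C@H](Cl)C1
F8 | step 9 | tert-butyl{[(3R)-7-(benzenesulfinyl)-6-[(3R,4R)-4-bromo-3-chloro-4-methylcyclohexylidene]-2-methylhept-1-en-3-yl]oxy}dimethylsilane | C=C(C)[C@H](O[Si](C)(C)C(C)(C)C)CCC(CS(=O)c1ccccc1)=C1CC[C@@](C)(Br)[C@H](Cl)C1
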